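## The problem

The target joins a 6-methoxy-2,8-dimethyl-2H-chromene to a hexahydroinden-4-one through one CH2 group, which links chromene C2 to C6 of a fully substituted enone (C4=O, C5=C6) in ring C. C5 carries the 2-hydroxy-2-methylpropyl chain. Ring D is a cyclopentane whose fusion carbons C3a and C7a are adjacent quaternary stereocentres with trans methyl groups, so ring C is trans-fused. The third stereocentre, chromene C2 (R), is quaternary and oxygen-bearing, and the CH2 link and the sp2 carbon C6 separate it from the ring-fusion pair. Neither element can control the other, so both halves must be made as single enantiomers and then joined. No stereocentre bears hydrogen: nothing can epimerise, and nothing can be corrected later. The sensitive functions are the chromene C3=C4 bond (styrene-like, reactive toward radicals, hydrogen-atom donors, electrophiles and acid), the tertiary alcohol, and every position β to the aryloxy oxygen, where a carbanion or a carbonyl-activated CH2 next to C2 expels the phenoxide, also vinylogously through the enone. The key step rests on one feature: C3a and C7a each carry exactly one carbon outside ring D (C4 and C7), so ring D with these two carbons is a C2-symmetric trans-1,2-dimethylcyclopentane-1,2-dicarboxylic acid derivative.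

## Retrosynthesis

**34 ⇒ 33.** No skeletal bond is cut; the C3=C4 double bond of the pyran ring is removed, which leads back to the 3,4-dihydro compound 33. The styrene-type bond is the one function that a radical closure of ring C and a hydrogen-atom-transfer hydration cannot tolerate, so it is carried as a chroman and unveiled last. The forward step is a quinone dehydrogenation. It must find only the chroman C4–H: the enone cannot be dehydrogenated, because its γ-carbons (C7 and the CH2 link) are flanked by quaternary carbons.

**33 ⇒ 32 ⇒ 30 + 31.** The tertiary C–O bond is cut (hydration of the isopropenyl group of 32), then the bond from C5 to the side-chain CH2. C5 is the α-carbon of a tetrasubstituted enone and cannot be alkylated as an enolate, so the side chain is brought in by cross-coupling of the 5-iodoenone 30 with the methallylstannane 31. The forward hydration must choose the 1,1-disubstituted alkene over the electron-poor enone; with the chroman in place there is no third alkene.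

**30 ⇒ 29 ⇒ 28.** The C5–I bond is removed (29), then the C7–C6 bond of ring C is cut to the iodo ynone 28. The neighbouring cuts, C5=C6 by aldol condensation or C4–C5 by acylation of a C6 ketone enolate, need a ketone at C6, which lies β to the aryloxy-substituted C2 and would eliminate. A radical at C7 adding to the β-carbon of an ynone avoids any such carbonyl. The forward closure must be 6-endo and must outrun reduction of the C7 radical.

**28 ⇒ 13 + 25.** The C4–C5 bond between the acyl carbon and the alkyne is cut, which gives the ring D acid 13 and the chroman alkyne 25. The alkyne is the linchpin that supplies C5 and C6. Its terminal carbanion is far from the aryloxy group and cannot eliminate, unlike any organometallic placed on the CH2 link. Each fragment now holds only its own stereocentres.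

**25 ⇒ 24 ⇒ 23.** After removal of the silyl cap (24), the aryl C8a–O bond is cut to the bromoaryl tertiary alcohol 23. Cutting the O–C2 bond instead would make the phenol attack a tertiary carbon, with inversion at best and racemisation at worst. Forming the aryl–oxygen bond leaves the C2–O bond, and with it the configuration, untouched. The forward reaction is an intramolecular aryl etherification of a tertiary alcohol.

**23 ⇒ 22 + 21; 18 ⇒ 16 + 17; 16 ⇒ 14.** The C3–C4 bond is cut between the epoxide 22 and the benzylic Grignard reagent 21, which comes from the bromide 20 and the arene 19. Epoxide 22 comes from the hydroxy tosylate 18, whose bond from the CH2 link to the alkyne is cut to the glycidyl tosylate 16 and the acetylide 17. Both arms of the tertiary carbinol thus grow from the two electrophilic CH2 groups of 16. Its single stereocentre comes from asymmetric epoxidation of the allylic alcohol 14 via the epoxy alcohol 15.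

**13 ⇒ 10 ⇒ 9 ⇒ 8 ⇒ 7.** These are functional-group changes only. The C4 acid and the C7 iodide both derive from CH2OH groups of the C2-symmetric diol 8 (through the silyl ether 9 and the iodide 10), and 8 derives from the diester 7. The two arms of 8 are homotopic, so their differentiation is a mono- versus bis-functionalisation problem and not a selectivity problem.

**7 ⇒ 3 + 4 (key disconnection).** The bonds C3a–C3 and C7a–C1 are cut, which removes the three CH2 groups of ring D as the dihalide 4 and leaves the acyclic succinate 3, reacting through its bis-enolate 5 and the mono-alkylated enolate 6. Cutting C3a–C7a instead would require joining two fully substituted carbons. Cutting elsewhere in ring D would leave the two quaternary centres to be set without a ring. The precursor has no fixed stereocentre; the forward step must create two quaternary carbons, trans to each other and in one absolute sense.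

**3 ⇒ 1 + 2.** Both ester bonds are cut, which gives the diacid 1 (any diastereomer mixture) and two molecules of the auxiliary alcohol 2, one for each carboxyl group.

## Roads not taken

**Alternative 1: one-carbon ring expansion of a benzofuranone.**
- **Cut and key step.** C4 is excised from the pyran ring (bonds C4–C4a and C3–C4), which leaves the benzofuranone A2 with the C2 quaternary centre already present. Forward, a Lewis-acid-promoted insertion of a silylated diazomethane carbon between the carbonyl and aryl carbons (aryl migration, Tiffeneau–Demjanov type) gives the chroman-3-one A1. Reduction and dehydration would then give the chromene.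
- **Merits.** The stereocentre is set on a small, rigid bicycle. The double bond arrives by ionic dehydration, so no late quinone dehydrogenation is needed; in this respect the road is better than the chosen one.
- **Weak points.** The migration must favour aryl over the oxygen-bearing quaternary C2, and the product ketone A1 can be homologated again. The arm on C2 of A1 is a one-carbon CH2O unit. Turning it into the CH2 link means substitution at a neopentyl carbon β to the aryloxy oxygen, or an organometallic there, which eliminates. The early chromene double bond would also have to survive the construction of ring C.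
- **Comparison.** The road says nothing about the vicinal quaternary centres of ring D. The chosen plan sets against the shorter pyran synthesis a stereocentre of known sense from an asymmetric epoxidation, a three-carbon arm ending in a non-eliminating acetylide (25), and a solution for ring D.

**Alternative 2: epoxide ring contraction forges the quaternary–quaternary bond.**
- **Cut and key step.** The C3a–C7a bond is cut by a retro-1,2-shift to the tetrasubstituted cyclohexene oxide A4. Forward, a boron Lewis acid opens the epoxide at the carbon flanked by CH2, and the neighbouring quaternary carbon migrates. This contracts the ring to the acetyl cyclopentane A3, from which a Claisen-type closure would give the bicyclic dione A5.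
- **Merits.** The hardest bond is made by a stereospecific shift. A3 already contains C4, C5, C6 and C7, so ring C could be closed without tin; in carbon economy and in the ring C closure this road is better than the chosen one.
- **Weak points.** A4 must first be made as one enantiomer and one diastereomer with a quaternary centre next to a tetrasubstituted epoxide. Methyl shift, proton loss to an allylic alcohol and opening at the other epoxide carbon compete with the desired migration. From A5, the CH2 link would have to be attached at C6 as a chromanylmethyl nucleophile, which is a β-aryloxy organometallic. The two carbonyls of A5 would also have to be told apart.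
- **Comparison.** The chosen plan sets against the better carbon economy the C2 symmetry of 7 (no regiochemistry at any stage), absolute configuration from a cheap auxiliary in one step from commodity materials, and a fragment union through an alkyne that cannot eliminate.

**Alternative 3: alkyne linchpin and 6-endo radical closure of ring C on the chromene.**
- **Cut and key step.** The C7–C6 bond and the C5–I bond are cut to the chromene iodo ynone A7. Forward, a ditin/light atom-transfer chain closes ring C and leaves iodine at C5, which gives the 5-iodo analogue A6 of the target.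
- **Merits.** It is convergent, and ring closure and the C5 handle come in one step. It is two steps shorter than the end game chosen here (no separate iodination, no late dehydrogenation).
- **Weak points.** In A7 the chromene double bond is in place. The C5 vinyl radical is five atoms from C3 (C5, C6, CH2, C2, C3) and can cyclise 5-exo to a benzylic radical, in competition with iodine transfer. The road is also silent on the origin of the two quaternary centres.
- **Comparison.** The chosen plan keeps the linchpin and the 6-endo closure but runs them on the chroman 28 in a reductive chain. It pays two extra steps for a radical step with no competing cyclisation, and it supplies ring D.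

Key step: step 2

Assumption (remark on the chemistry): the (−)-menthyl groups are taken to direct the annulation of the α,α'-dimethyl bis-enolate in the same sense as for the unsubstituted succinate, so that 7 is the (1S,2S) diester; were the sense reversed, (+)-menthol would replace 2 in step 1 with nothing else changed.

## Route

Step 1
Reactants: 1 2,3-dimethylsuccinic acid (mixture of meso and racemic forms); 2 (−)-menthol, (1R,2S,5R)-2-isopropyl-5-methylcyclohexanol (two equivalents are incorporated, one per carboxyl group)
Product: 3 bis[(1R,2S,5R)-menthyl] 2,3-dimethylsuccinate (mixture of diastereomers at C2 and C3)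
Conditions: 2 (2.2 equiv), TsOH·H2O (cat.), toluene, reflux, Dean–Stark trap
Reagents that add atoms: (−)-menthol (the second equivalent of 2, which esterifies the second carboxyl group), CC(C)[C@@H]1CC[C@@H](C)C[C@H]1O
Why: Double Fischer esterification driven by azeotropic removal of water: each carboxyl group of 1 takes up one molecule of 2, so the diester holds two menthyl groups. The configuration at the two α-carbons is irrelevant because both become enolate carbons in step 2.

Step 2
Reactants: 3 bis[(1R,2S,5R)-menthyl] 2,3-dimethylsuccinate; 4 1-bromo-3-chloropropane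
Product: 7 bis[(1R,2S,5R)-menthyl] (1S,2S)-1,2-dimethylcyclopentane-1,2-dicarboxylate, via dilithium bis-enolate 5 (not isolated), via chloropropyl lithium enolate 6 (not isolated)
Conditions: lithium 2,2,6,6-tetramethylpiperidide (LiTMP, 2.3 equiv, from 2,2,6,6-tetramethylpiperidine and n-BuLi), THF, −78 °C; then 4 (1.05 equiv), −78 °C → rt
Reagents that add atoms: none
Why: Two equivalents of LiTMP convert 3 into the vicinal bis-enolate 5, which erases both α-stereocentres of the diastereomer mixture. The first C-alkylation is an SN2 displacement of the bromide of 4, which reacts far faster than the chloride, and gives the chloropropyl enolate 6 with the first quaternary centre. On warming, the remaining enolate displaces the chloride in a 5-exo-tet closure that forms ring D and the second quaternary centre. The closest known reaction is the double alkylation of the dianion of dimenthyl succinate with α,ω-dihalides to trans-cycloalkane-1,2-dicarboxylates; the α,α'-dimethyl substrate extends it to two quaternary carbons. The configuration of the first centre (S) is set by the menthyl groups, which shield one face of the chelated bis-enolate. The second centre is set relative to the first in the ring closure, where the ester on the new quaternary carbon and the menthyloxy enolate avoid each other, so the ester groups end up trans. The step needs C- over O-alkylation (lithium counter-ion, soft primary halide), ring closure over a second intermolecular alkylation (1:1 stoichiometry, fast 5-exo mode) and trans over cis (anti arrangement of the ester groups in the cyclisation). Because 7 is C2-symmetric, its ester groups are homotopic and no later step has to tell them apart.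

Step 3
Reactants: 7 bis[(1R,2S,5R)-menthyl] (1S,2S)-1,2-dimethylcyclopentane-1,2-dicarboxylate
Product: 8 [(1S,2S)-1,2-dimethylcyclopentane-1,2-diyl]dimethanol
Conditions: LiAlH4, THF, reflux; aqueous NaOH work-up
Reagents that add atoms: none
Why: Hydride reduction of both hindered esters, which is far easier than their hydrolysis; no stereocentre is touched and the auxiliary 2 is recovered.

Step 4
Reactants: 8 [(1S,2S)-1,2-dimethylcyclopentane-1,2-diyl]dimethanol
Product: 9 [(1S,2S)-2-({[tert-butyl(dimethyl)silyl]oxy}methyl)-1,2-dimethylcyclopentyl]methanol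
Conditions: NaH (1.0 equiv), THF, rt; then TBSCl (1.0 equiv)
Reagents that add atoms: tert-butyl(chloro)dimethylsilane, CC(C)(C)[Si](C)(C)Cl
Why: Mono-silylation of a symmetrical diol through its sparingly soluble monosodium alkoxide; the two hydroxyl groups are homotopic, so only mono- versus bis-silylation has to be controlled.

Step 5
Reactants: 9 [(1S,2S)-2-({[tert-butyl(dimethyl)silyl]oxy}methyl)-1,2-dimethylcyclopentyl]methanol
Product: 10 tert-butyl{[(1S,2S)-2-(iodomethyl)-1,2-dimethylcyclopentyl]methoxy}dimethylsilane
Conditions: PPh3, I2, imidazole, toluene, 90 °C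
Reagents that add atoms: iodine, II
Why: Appel-type iodination through the alkoxyphosphonium salt; the neopentyl position needs heat but no cation is formed, so no skeletal rearrangement is expected, and the buffered medium spares the silyl ether.

Step 6
Reactants: 10 tert-butyl{[(1S,2S)-2-(iodomethyl)-1,2-dimethylcyclopentyl]methoxy}dimethylsilane
Product: 13 (1S,2S)-2-(iodomethyl)-1,2-dimethylcyclopentane-1-carboxylic acid, via iodo alcohol 11 (not isolated), via iodo aldehyde 12 (not isolated)
Conditions: CrO3, H2SO4, H2O, acetone, 0 °C → rt
Reagents that add atoms: water, O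
Why: Jones oxidation: the aqueous acid cleaves the silyl ether and the alcohol is oxidised through the aldehyde hydrate to the acid; the primary iodide is inert, and lactonisation onto it would need a trans-fused bicyclo[3.3.0] lactone.

Step 7
Reactants: 14 2-methylprop-2-en-1-ol
Product: 16 (R)-(2-methyloxiran-2-yl)methyl 4-methylbenzenesulfonate, via (S)-2-methylglycidol 15 (not isolated)
Conditions: Ti(OiPr)4 (5 mol %), L-(+)-diisopropyl tartrate (6 mol %), cumene hydroperoxide, 3 Å molecular sieves, CH2Cl2, −20 °C; then P(OMe)3; then TsCl, Et3N, DMAP (cat.), −10 °C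
Reagents that add atoms: cumene hydroperoxide, CC(C)(OO)c1ccccc1; 4-methylbenzenesulfonyl chloride, Cc1ccc(cc1)S(Cl)(=O)=O
Why: Sharpless asymmetric epoxidation with in situ tosylation, which avoids isolating the water-soluble epoxy alcohol; L-(+)-tartrate delivers oxygen to the face that gives the (S)-epoxy alcohol, as with allyl alcohol and (E)-allylic alcohols. Tosylation changes only the descriptor (S to R), and the crystalline tosylate can be recrystallised to raise the enantiomeric purity.

Step 8
Reactants: 16 (R)-(2-methyloxiran-2-yl)methyl 4-methylbenzenesulfonate; 17 lithium (trimethylsilyl)acetylide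
Product: 18 (R)-2-hydroxy-2-methyl-5-(trimethylsilyl)pent-4-yn-1-yl 4-methylbenzenesulfonate
Conditions: BF3·OEt2, THF, −78 °C
Reagents that add atoms: none
Why: BF3-promoted opening of the epoxide by the alkynyllithium at its unsubstituted carbon; the electron-poor CH2OTs group disfavours ionisation at the tertiary carbon, the tosylate is not displaced at −78 °C, and the stereocentre is not a reacting site.

Step 9
Reactants: 19 2-bromo-5-methoxy-1,3-dimethylbenzene (4-bromo-3,5-dimethylanisole)
Product: 20 2-bromo-1-(bromomethyl)-5-methoxy-3-methylbenzene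
Conditions: NBS (1.0 equiv), AIBN (cat.), PhCF3, 80 °C
Reagents that add atoms: N-bromosuccinimide, BrN1C(=O)CCC1=O
Why: Wohl–Ziegler benzylic bromination; the two methyl groups are equivalent, so only mono- versus dibromination must be held by stoichiometry, and radical conditions in a non-polar solvent suppress ring bromination.

Step 10
Reactants: 20 2-bromo-1-(bromomethyl)-5-methoxy-3-methylbenzene; 18 (R)-2-hydroxy-2-methyl-5-(trimethylsilyl)pent-4-yn-1-yl 4-methylbenzenesulfonate
Product: 23 (S)-1-(2-bromo-5-methoxy-3-methylphenyl)-3-methyl-6-(trimethylsilyl)hex-5-yn-3-ol, via benzylmagnesium bromide 21 (not isolated), via (R)-epoxide 22 (not isolated)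
Conditions: Mg, Et2O, 0 °C (20 to 21); NaH, THF, 0 °C → rt (18 to 22); then 22 added to 21, CuI (10 mol %), THF, −30 → 0 °C
Reagents that add atoms: none
Why: Base closes the β-hydroxy tosylate to the terminal epoxide, and the copper-catalysed Grignard opening then takes place at the CH2 terminus; magnesium inserts into the benzylic C–Br bond much faster than into the aryl C–Br bond. The stereocentre keeps all four bonds throughout, and its descriptor changes (R to S) only because the priorities change.

Step 11
Reactants: 23 (S)-1-(2-bromo-5-methoxy-3-methylphenyl)-3-methyl-6-(trimethylsilyl)hex-5-yn-3-ol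
Product: 24 trimethyl{3-[(2S)-6-methoxy-2,8-dimethyl-3,4-dihydro-2H-chromen-2-yl]prop-1-yn-1-yl}silane
Conditions: Pd(OAc)2 (3 mol %), 2-(di-tert-butylphosphino)-1,1'-binaphthyl (4 mol %), Cs2CO3, toluene, 80 °C
Reagents that add atoms: none
Why: Intramolecular Buchwald–Hartwig etherification to a six-membered ring; the tertiary alkoxide has no hydrogen on the carbinol carbon, so β-hydride elimination is impossible. The C2–O bond is not broken, so the configuration is retained, and the silyl cap keeps the alkyne out of the coupling.

Step 12
Reactants: 24 trimethyl{3-[(2S)-6-methoxy-2,8-dimethyl-3,4-dihydro-2H-chromen-2-yl]prop-1-yn-1-yl}silane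
Product: 25 (2S)-6-methoxy-2,8-dimethyl-2-(prop-2-yn-1-yl)-3,4-dihydro-2H-chromene
Conditions: K2CO3, MeOH, rt
Reagents that add atoms: none
Why: Base-catalysed methanolysis of the alkynyl–silicon bond; nothing else in 24 reacts with methoxide at room temperature.

Step 13
Reactants: 13 (1S,2S)-2-(iodomethyl)-1,2-dimethylcyclopentane-1-carboxylic acid; 25 (2S)-6-methoxy-2,8-dimethyl-2-(prop-2-yn-1-yl)-3,4-dihydro-2H-chromene
Product: 28 1-[(1S,2S)-2-(iodomethyl)-1,2-dimethylcyclopentyl]-4-[(2S)-6-methoxy-2,8-dimethyl-3,4-dihydro-2H-chromen-2-yl]but-2-yn-1-one, via acid chloride 26 (not isolated), via alkynylzinc chloride 27 (not isolated)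
Conditions: (COCl)2, DMF (cat.), CH2Cl2, 0 °C → rt (13 to 26); n-BuLi, THF, −78 °C, then ZnCl2, → 0 °C (25 to 27); then Pd(PPh3)4 (5 mol %), THF, 0 °C → rt
Reagents that add atoms: none
Why: Negishi acylation of an alkynylzinc with an acid chloride forms C4–C5 and stops at the ynone. The neutral medium protects the propargylic CH2 next to the aryloxy-substituted carbon from base-induced isomerisation and elimination, and the neopentyl iodide is inert to the zinc reagent and to the catalyst at room temperature.

Step 14
Reactants: 28 1-[(1S,2S)-2-(iodomethyl)-1,2-dimethylcyclopentyl]-4-[(2S)-6-methoxy-2,8-dimethyl-3,4-dihydro-2H-chromen-2-yl]but-2-yn-1-one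
Product: 29 (3aS,7aR)-6-{[(2S)-6-methoxy-2,8-dimethyl-3,4-dihydro-2H-chromen-2-yl]methyl}-3a,7a-dimethyl-1,2,3,3a,7,7a-hexahydro-4H-inden-4-one
Conditions: Bu3SnH (1.3 equiv, syringe pump), AIBN (0.2 equiv), benzene (0.005 M), 80 °C
Reagents that add atoms: none
Why: Tin-hydride radical cyclisation: iodine abstraction gives the primary C7 radical, which adds in a polarity-matched 6-endo mode to the ynone β-carbon C6, and the C5 vinyl radical then takes hydrogen from the stannane. The 5-exo alternative would build a trans-fused bicyclo[3.3.0]octanone and is excluded by strain. No stereocentre is formed, and the chroman offers no double bond to the vinyl radical.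

Step 15
Reactants: 29 (3aS,7aR)-6-{[(2S)-6-methoxy-2,8-dimethyl-3,4-dihydro-2H-chromen-2-yl]methyl}-3a,7a-dimethyl-1,2,3,3a,7,7a-hexahydro-4H-inden-4-one
Product: 30 (3aS,7aR)-5-iodo-6-{[(2S)-6-methoxy-2,8-dimethyl-3,4-dihydro-2H-chromen-2-yl]methyl}-3a,7a-dimethyl-1,2,3,3a,7,7a-hexahydro-4H-inden-4-one
Conditions: I2, pyridine, DMAP (cat.), CH2Cl2, rt
Reagents that add atoms: iodine, II
Why: Baylis–Hillman-type α-iodination of an enone: the amine adds at C6, the enolate is iodinated at C5 and the amine leaves. C5 bears the only vinylic hydrogen, and the arene is not iodinated in the absence of an oxidant.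

Step 16
Reactants: 30 (3aS,7aR)-5-iodo-6-{[(2S)-6-methoxy-2,8-dimethyl-3,4-dihydro-2H-chromen-2-yl]methyl}-3a,7a-dimethyl-1,2,3,3a,7,7a-hexahydro-4H-inden-4-one; 31 tributyl(2-methylprop-2-en-1-yl)stannane
Product: 32 (3aS,7aR)-6-{[(2S)-6-methoxy-2,8-dimethyl-3,4-dihydro-2H-chromen-2-yl]methyl}-3a,7a-dimethyl-5-(2-methylprop-2-en-1-yl)-1,2,3,3a,7,7a-hexahydro-4H-inden-4-one
Conditions: Pd2(dba)3 (5 mol %), AsPh3 (20 mol %), CuI (10 mol %), NMP, 50 °C
Reagents that add atoms: none
Why: Stille coupling of an α-iodoenone with an allylstannane under ligand- and copper-accelerated conditions; the methallyl group is symmetrical, so transfer through either terminus gives the same product.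

Step 17
Reactants: 32 (3aS,7aR)-6-{[(2S)-6-methoxy-2,8-dimethyl-3,4-dihydro-2H-chromen-2-yl]methyl}-3a,7a-dimethyl-5-(2-methylprop-2-en-1-yl)-1,2,3,3a,7,7a-hexahydro-4H-inden-4-one
Product: 33 (3aS,7aR)-5-(2-hydroxy-2-methylpropyl)-6-{[(2S)-6-methoxy-2,8-dimethyl-3,4-dihydro-2H-chromen-2-yl]methyl}-3a,7a-dimethyl-1,2,3,3a,7,7a-hexahydro-4H-inden-4-one
Conditions: Co(acac)2 (20 mol %), PhSiH3, O2 (1 atm), i-PrOH, rt
Reagents that add atoms: dioxygen, O=O
Why: Mukaiyama hydration: hydrogen-atom transfer to the 1,1-disubstituted alkene gives the tertiary radical, which is trapped by oxygen and reduced to the Markovnikov alcohol. The tetrasubstituted, electron-poor enone bond does not accept the hydrogen atom, and no styrene-type bond is present at this stage.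

Step 18
Reactants: 33 (3aS,7aR)-5-(2-hydroxy-2-methylpropyl)-6-{[(2S)-6-methoxy-2,8-dimethyl-3,4-dihydro-2H-chromen-2-yl]methyl}-3a,7a-dimethyl-1,2,3,3a,7,7a-hexahydro-4H-inden-4-one
Product: 34 (3aS,7aR)-5-(2-hydroxy-2-methylpropyl)-6-{[(2R)-6-methoxy-2,8-dimethyl-2H-chromen-2-yl]methyl}-3a,7a-dimethyl-1,2,3,3a,7,7a-hexahydro-4H-inden-4-one (CNP0295366.2)
Conditions: DDQ (1.5 equiv), benzene, reflux
Reagents that add atoms: none
Why: Quinone dehydrogenation of a chroman: hydride abstraction from benzylic C4 (cation stabilised by the ring oxygen through the ortho position) and loss of a C3 proton. The enone cannot be dehydrogenated because both its γ-carbons are flanked by quaternary carbons. C2 is untouched, and its descriptor changes from S to R only because C3 becomes sp2.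

## Compound list

1 | 2,3-dimethylsuccinic acid (diastereomer mixture) | CC(C(=O)O)C(C)C(=O)O | starting material
2 | (−)-menthol, (1R,2S,5R)-2-isopropyl-5-methylcyclohexanol | CC(C)[C@@H]1CC[C@@H](C)C[C@H]1O | starting material
3 | bis[(1R,2S,5R)-menthyl] 2,3-dimethylsuccinate | CC(C(=O)O[C@@H]1C[C@H](C)CC[C@H]1C(C)C)C(C)C(=O)O[C@@H]1C[C@H](C)CC[C@H]1C(C)C | intermediate
4 | 1-bromo-3-chloropropane | ClCCCBr | starting material
5 | dilithium bis-enolate of 3 | [Li+].[Li+].[O-]C(O[C@@H]1C[C@H](C)CC[C@H]1C(C)C)=C(C)C(C)=C([O-])O[C@@H]1C[C@H](C)CC[C@H]1C(C)C | intermediate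
6 | lithium enolate of bis[(1R,2S,5R)-menthyl] (S)-2-(3-chloropropyl)-2,3-dimethylsuccinate | [Li+].[O-]C(O[C@@H]1C[C@H](C)CC[C@H]1C(C)C)=C(C)[C@](C)(CCCCl)C(=O)O[C@@H]1C[C@H](C)CC[C@H]1C(C)C | intermediate
7 | bis[(1R,2S,5R)-menthyl] (1S,2S)-1,2-dimethylcyclopentane-1,2-dicarboxylate | O=C(O[C@@H]1C[C@H](C)CC[C@H]1C(C)C)[C@@]2(C)CCC[C@]2(C)C(=O)O[C@@H]1C[C@H](C)CC[C@H]1C(C)C | intermediate
8 | [(1S,2S)-1,2-dimethylcyclopentane-1,2-diyl]dimethanol | OC[C@@]1(C)CCC[C@]1(C)CO | intermediate
9 | [(1S,2S)-2-({[tert-butyl(dimethyl)silyl]oxy}methyl)-1,2-dimethylcyclopentyl]methanol | CC(C)(C)[Si](C)(C)OC[C@@]1(C)CCC[C@]1(C)CO | intermediate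
10 | tert-butyl{[(1S,2S)-2-(iodomethyl)-1,2-dimethylcyclopentyl]methoxy}dimethylsilane | CC(C)(C)[Si](C)(C)OC[C@@]1(C)CCC[C@]1(C)CI | intermediate
11 | [(1S,2S)-2-(iodomethyl)-1,2-dimethylcyclopentyl]methanol | OC[C@@]1(C)CCC[C@]1(C)CI | intermediate
12 | (1S,2S)-2-(iodomethyl)-1,2-dimethylcyclopentane-1-carbaldehyde | O=C[C@@]1(C)CCC[C@]1(C)CI | intermediate
13 | (1S,2S)-2-(iodomethyl)-1,2-dimethylcyclopentane-1-carboxylic acid | OC(=O)[C@@]1(C)CCC[C@]1(C)CI | intermediate
14 | 2-methylprop-2-en-1-ol | CC(=C)CO | starting material
15 | (S)-2-methylglycidol, (S)-(2-methyloxiran-2-yl)methanol | OC[C@@]1(C)CO1 | intermediate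
16 | (R)-(2-methyloxiran-2-yl)methyl 4-methylbenzenesulfonate | Cc1ccc(cc1)S(=O)(=O)OC[C@@]1(C)CO1 | intermediate
17 | lithium (trimethylsilyl)acetylide | [Li]C#C[Si](C)(C)C | starting material
18 | (R)-2-hydroxy-2-methyl-5-(trimethylsilyl)pent-4-yn-1-yl 4-methylbenzenesulfonate | Cc1ccc(cc1)S(=O)(=O)OC[C@@](C)(CC#C[Si](C)(C)C)O | intermediate
19 | 2-bromo-5-methoxy-1,3-dimethylbenzene | COc1cc(C)c(Br)c(C)c1 | starting material
20 | 2-bromo-1-(bromomethyl)-5-methoxy-3-methylbenzene | COc1cc(C)c(Br)c(CBr)c1 | intermediate
21 | (2-bromo-5-methoxy-3-methylbenzyl)magnesium bromide | COc1cc(C)c(Br)c(C[Mg]Br)c1 | intermediate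
22 | (R)-trimethyl[3-(2-methyloxiran-2-yl)prop-1-yn-1-yl]silane | C[Si](C)(C)C#CC[C@]1(C)CO1 | intermediate
23 | (S)-1-(2-bromo-5-methoxy-3-methylphenyl)-3-methyl-6-(trimethylsilyl)hex-5-yn-3-ol | COc1cc(C)c(Br)c(c1)CC[C@@](C)(CC#C[Si](C)(C)C)O | intermediate
24 | trimethyl{3-[(2S)-6-methoxy-2,8-dimethyl-3,4-dihydro-2H-chromen-2-yl]prop-1-yn-1-yl}silane | COc1cc(C)c2c(c1)CC[C@@](C)(CC#C[Si](C)(C)C)O2 | intermediate
25 | (2S)-6-methoxy-2,8-dimethyl-2-(prop-2-yn-1-yl)-3,4-dihydro-2H-chromene | COc1cc(C)c2c(c1)CC[C@@](C)(CC#C)O2 | intermediate
26 | (1S,2S)-2-(iodomethyl)-1,2-dimethylcyclopentane-1-carbonyl chloride | ClC(=O)[C@@]1(C)CCC[C@]1(C)CI | intermediate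
27 | chloro{3-[(2S)-6-methoxy-2,8-dimethyl-3,4-dihydro-2H-chromen-2-yl]prop-1-yn-1-yl}zinc | COc1cc(C)c2c(c1)CC[C@@](C)(CC#C[Zn]Cl)O2 | intermediate
28 | 1-[(1S,2S)-2-(iodomethyl)-1,2-dimethylcyclopentyl]-4-[(2S)-6-methoxy-2,8-dimethyl-3,4-dihydro-2H-chromen-2-yl]but-2-yn-1-one | COc1cc(C)c2c(c1)CC[C@@](C)(CC#CC(=O)[C@@]1(C)CCC[C@]1(C)CI)O2 | intermediate
29 | (3aS,7aR)-6-{[(2S)-6-methoxy-2,8-dimethyl-3,4-dihydro-2H-chromen-2-yl]methyl}-3a,7a-dimethyl-1,2,3,3a,7,7a-hexahydro-4H-inden-4-one | COc1cc(C)c2c(c1)CC[C@@](C)(CC1=CC(=O)[C@@]3(C)CCC[C@]3(C)C1)O2 | intermediate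
30 | (3aS,7aR)-5-iodo-6-{[(2S)-6-methoxy-2,8-dimethyl-3,4-dihydro-2H-chromen-2-yl]methyl}-3a,7a-dimethyl-1,2,3,3a,7,7a-hexahydro-4H-inden-4-one | COc1cc(C)c2c(c1)CC[C@@](C)(CC1=C(I)C(=O)[C@@]3(C)CCC[C@]3(C)C1)O2 | intermediate
31 | tributyl(2-methylprop-2-en-1-yl)stannane | CCCC[Sn](CCCC)(CCCC)CC(C)=C | starting material
32 | (3aS,7aR)-6-{[(2S)-6-methoxy-2,8-dimethyl-3,4-dihydro-2H-chromen-2-yl]methyl}-3a,7a-dimethyl-5-(2-methylprop-2-en-1-yl)-1,2,3,3a,7,7a-hexahydro-4H-inden-4-one | COc1cc(C)c2c(c1)CC[C@@](C)(CC1=C(CC(C)=C)C(=O)[C@@]3(C)CCC[C@]3(C)C1)O2 | intermediate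
33 | (3aS,7aR)-5-(2-hydroxy-2-methylpropyl)-6-{[(2S)-6-methoxy-2,8-dimethyl-3,4-dihydro-2H-chromen-2-yl]methyl}-3a,7a-dimethyl-1,2,3,3a,7,7a-hexahydro-4H-inden-4-one | COc1cc(C)c2c(c1)CC[C@@](C)(CC1=C(CC(C)(C)O)C(=O)[C@@]3(C)CCC[C@]3(C)C1)O2 | intermediate
34 | (3aS,7aR)-5-(2-hydroxy-2-methylpropyl)-6-{[(2R)-6-methoxy-2,8-dimethyl-2H-chromen-2-yl]methyl}-3a,7a-dimethyl-1,2,3,3a,7,7a-hexahydro-4H-inden-4-one | COc1cc(C)c2c(c1)C=C[C@@](C)(CC1=C(CC(C)(C)O)C(=O)[C@@]3(C)CCC[C@]3(C)C1)O2 | target

## Step count and least certain steps

Total step count: 18. Longest linear sequence: 12 steps (steps 1–6 and 13–18, from 1). The chroman branch (steps 7, 8, 10, 11, 12, with step 9 feeding step 10) is convergent and joins at step 13.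

**Step 2 (key step).** The menthyl groups may discriminate the faces of the tetrasubstituted bis-enolate poorly or in the reverse sense. The hindered enolate may also eliminate HX from the dihalide or fail to close on the chloride, leaving mono-alkylated material and cis diester. A reversed sense alone is answered by (+)-menthol in step 1. The fallback with a different approach sets out from 1 and returns at 8. Esterification of 1 with methanol would give dimethyl 2,3-dimethylsuccinate F1. The same bis-enolate annulation with 4, without an auxiliary, would give racemic trans-dimethyl 1,2-dimethylcyclopentane-1,2-dicarboxylate F2 after removal of any cis isomer. Saponification (KOH, ethylene glycol, heat) would give racemic trans-1,2-dimethylcyclopentane-1,2-dicarboxylic acid F3. Classical resolution through a crystalline salt with an enantiopure amine, for example the appropriate enantiomer of 1-phenylethylamine, would give (1S,2S)-1,2-dimethylcyclopentane-1,2-dicarboxylic acid F4, and LiAlH4 reduction of F4 gives 8.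

**Step 14.** The 6-endo closure onto the linear ynone in the trans-fused series may be slower than hydrogen transfer to the C7 radical, or stannyl radicals may add to the ynone. The result would be simple deiodination or hydrostannation. The fallback sets out from 28 and returns at 29; it replaces the alkyne acceptor by an alkene and the vinyl radical by an α-keto radical. Semi-hydrogenation of 28 (H2, Pd/CaCO3 poisoned with Pb(OAc)2, quinoline) would give the (Z)-enone F5. A 6-endo-trig tin-hydride cyclisation of F5 would give the saturated ketone F6 as a mixture of C6 epimers. Enolisation of F6 is possible only toward C5 (TMSOTf, Et3N) and would give the trimethylsilyl enol ether F7. Saegusa–Ito oxidation of F7 (Pd(OAc)2, MeCN) restores the C5=C6 bond and gives 29.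

**Step 15.** Conjugate addition of the amine to the doubly substituted β-carbon C6 may be too slow, so the iodination stalls. The fallback sets out from 28 and returns at 30, skipping 29. It is an iodine atom-transfer cyclisation of 28 (Bu3SnSnBu3, 10 mol %, visible light, benzene, 0.2 M). With no hydride donor, the C5 vinyl radical takes iodine from a second molecule of 28 and gives 30 directly. No new compound is involved.

**Step 18.** Hydride abstraction at C4 may need forcing conditions, because the methoxy group is meta to the benzylic position. Under such conditions the aryl methyl group may be oxidised, or the acid-sensitive product and the tertiary alcohol may decompose. The fallback sets out from 29 and returns at 34. It moves the dehydrogenation to the robust enone stage and replaces the hydrogen-atom-transfer hydration by an ionic one. DDQ on 29 would give the chromene enone F8. Iodination of F8 as in step 15 would give the chromene iodoenone F9, which is identical with A6. Stille coupling of F9 with 31 would give the chromene methallyl enone F10. Oxymercuration of F10 (Hg(OAc)2, THF/H2O) would take place at the unhindered 1,1-disubstituted alkene, in preference to the hindered chromene bond, and give the organomercurial F11. Reduction of F11 with NaBH4/NaOH gives 34.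

## Further compounds

F1 | step 2 | dimethyl 2,3-dimethylsuccinate (diastereomer mixture) | COC(=O)C(C)C(C)C(=O)OC
F2 | step 2 | racemic trans-dimethyl 1,2-dimethylcyclopentane-1,2-dicarboxylate (both enantiomers drawn) | COC(=O)[C@@]1(C)CCC[C@]1(C)C(=O)OC.COC(=O)[C@]1(C)CCC[C@@]1(C)C(=O)OC
F3 | step 2 | racemic trans-1,2-dimethylcyclopentane-1,2-dicarboxylic acid (both enantiomers drawn) | OC(=O)[C@@]1(C)CCC[C@]1(C)C(O)=O.OC(=O)[C@]1(C)CCC[C@@]1(C)C(O)=O
F4 | step 2 | (1S,2S)-1,2-dimethylcyclopentane-1,2-dicarboxylic acid | OC(=O)[C@@]1(C)CCC[C@]1(C)C(O)=O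
F5 | step 14 | (Z)-1-[(1S,2S)-2-(iodomethyl)-1,2-dimethylcyclopentyl]-4-[(2S)-6-methoxy-2,8-dimethyl-3,4-dihydro-2H-chromen-2-yl]but-2-en-1-one | COc1cc(C)c2c(c1)CC[C@@](C)(C/C=C\C(=O)[C@@]1(C)CCC[C@]1(C)CI)O2
F6 | step 14 | (3aS,7aR)-6-{[(2S)-6-methoxy-2,8-dimethyl-3,4-dihydro-2H-chromen-2-yl]methyl}-3a,7a-dimethyloctahydro-4H-inden-4-one (C6 epimers) | COc1cc(C)c2c(c1)CC[C@@](C)(CC1CC(=O)[C@@]3(C)CCC[C@]3(C)C1)O2
F7 | step 14 | {[(3aS,7aR)-6-{[(2S)-6-methoxy-2,8-dimethyl-3,4-dihydro-2H-chromen-2-yl]methyl}-3a,7a-dimethyl-2,3,3a,6,7,7a-hexahydro-1H-inden-4-yl]oxy}trimethylsilane (C6 epimers) | COc1cc(C)c2c(c1)CC[C@@](C)(CC1C=C(O[Si](C)(C)C)[C@@]3(C)CCC[C@]3(C)C1)O2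
F0 | step 15 | none | none
F8 | step 18 | (3aS,7aR)-6-{[(2R)-6-methoxy-2,8-dimethyl-2H-chromen-2-yl]methyl}-3a,7a-dimethyl-1,2,3,3a,7,7a-hexahydro-4H-inden-4-one | COc1cc(C)c2c(c1)C=C[C@@](C)(CC1=CC(=O)[C@@]3(C)CCC[C@]3(C)C1)O2
F9 | step 18 | (3aS,7aR)-5-iodo-6-{[(2R)-6-methoxy-2,8-dimethyl-2H-chromen-2-yl]methyl}-3a,7a-dimethyl-1,2,3,3a,7,7a-hexahydro-4H-inden-4-one | COc1cc(C)c2c(c1)C=C[C@@](C)(CC1=C(I)C(=O)[C@@]3(C)CCC[C@]3(C)C1)O2
F10 | step 18 | (3aS,7aR)-6-{[(2R)-6-methoxy-2,8-dimethyl-2H-chromen-2-yl]methyl}-3a,7a-dimethyl-5-(2-methylprop-2-en-1-yl)-1,2,3,3a,7,7a-hexahydro-4H-inden-4-one | COc1cc(C)c2c(c1)C=C[C@@](C)(CC1=C(CC(C)=C)C(=O)[C@@]3(C)CCC[C@]3(C)C1)O2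
F11 | step 18 | {3-[(3aS,7aR)-6-{[(2R)-6-methoxy-2,8-dimethyl-2H-chromen-2-yl]methyl}-3a,7a-dimethyl-4-oxo-2,3,3a,4,7,7a-hexahydro-1H-inden-5-yl]-2-hydroxy-2-methylpropyl}mercury acetate (carbinol epimers) | COc1cc(C)c2c(c1)C=C[C@@](C)(CC1=C(CC(C)(O)C[Hg]OC(C)=O)C(=O)[C@@]3(C)CCC[C@]3(C)C1)O2
A1 | alternative 1 | (R)-2-[(benzyloxy)methyl]-6-methoxy-2,8-dimethylchroman-3-one | COc1cc(C)c2O[C@](C)(COCc3ccccc3)C(=O)Cc2c1
A2 | alternative 1 | (R)-2-[(benzyloxy)methyl]-5-methoxy-2,7-dimethyl-1-benzofuran-3(2H)-one | COc1cc(C)c2O[C@](C)(COCc3ccccc3)C(=O)c2c1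
A3 | alternative 2 | methyl 2-[(1R,2S)-2-acetyl-1,2-dimethylcyclopentyl]acetate | CC(=O)[C@@]1(C)CCC[C@]1(C)CC(=O)OC
A4 | alternative 2 | methyl 2-[(1R,2R,6S)-1,2,6-trimethyl-7-oxabicyclo[4.1.0]heptan-2-yl]acetate | COC(=O)C[C@@]1(C)CCC[C@]2(C)O[C@]12C
A5 | alternative 2 | (3aS,7aR)-3a,7a-dimethylhexahydro-1H-indene-4,6(5H,7H)-dione | O=C1CC(=O)[C@@]2(C)CCC[C@]2(C)C1
A6 | alternative 3 | (3aS,7aR)-5-iodo-6-{[(2R)-6-methoxy-2,8-dimethyl-2H-chromen-2-yl]methyl}-3a,7a-dimethyl-1,2,3,3a,7,7a-hexahydro-4H-inden-4-one | COc1cc(C)c2c(c1)C=C[C@@](C)(CC1=C(I)C(=O)[C@@]3(C)CCC[C@]3(C)C1)O2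
A7 | alternative 3 | 1-[(1S,2S)-2-(iodomethyl)-1,2-dimethylcyclopentyl]-4-[(2R)-6-methoxy-2,8-dimethyl-2H-chromen-2-yl]but-2-yn-1-one | COc1cc(C)c2c(c1)C=C[C@@](C)(CC#CC(=O)[C@@]1(C)CCC[C@]1(C)CI)O2
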